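**Strategy**

Ring B, the cyclohexadienone (C1 ketone, C2 acetyl-bearing, C3 and C5 enol carbons, C4 quaternary, C6 bridge-bearing), is an enolised 2-acylcyclohexane-1,3,5-trione, a folded tetraketide in which C1 and C3 are acyl carbons and C2 and C4 enolate carbons. It is cut at C3–C4 and C1–C2 into the γ-carbanion of a β-keto ester dianion that already carries methyl and geranyl on C4, and diketene. One operation acylates C4 (C3–C4, quaternary centre) and closes the ring by Claisen condensation (C1–C2), as in acylphloroglucinol biosynthesis. The racemic ring is resolved and then joined through CH2 to the prenylated butyrylphloroglucinol ring A.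

Key step: step 2

Remark: the enolised triketones are written in the tautomeric form of the target SMILES; their tautomers interconvert and share the single stereocentre C4, so this choice does not affect the route.

**Route**

Step 1
Reactants: 1 methyl 3-oxopentanoate; 2 geranyl bromide
Product: 3 methyl (6E)-4,7,11-trimethyl-3-oxododeca-6,10-dienoate (racemic at C4)
Conditions: LiN(i-Pr)2 (2.1 equiv), THF, 0 °C; 2, 0 to 25 °C; aq. HCl
Reagents that add atoms: none
Why: Dianion γ-alkylation of a β-keto ester: the second equivalent of base removes a C4 proton and this more basic carbanion displaces bromide at the primary allylic carbon of 2 (SN2, E-alkene retained), while the new C4 stereocentre forms as a racemate that is erased by enolisation in step 2.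

Step 2
Reactants: 3 methyl (6E)-4,7,11-trimethyl-3-oxododeca-6,10-dienoate; 4 diketene
Product: 6 racemic 2-acetyl-4-geranyl-3,5-dihydroxy-4-methylcyclohexa-2,5-dien-1-one, via triketo ester 5 (not isolated)
Conditions: LiN(i-Pr)2 (2.1 equiv), THF, −78 to 0 °C; 4 (1.1 equiv), −78 °C; then Mg(OMe)2 (2 equiv), MeOH, 60 °C; aq. HCl
Reagents that add atoms: none
Why: The dianion of 3 attacks the strained lactone carbonyl of 4 through its more basic γ-carbon C4, which forms C3–C4 and the quaternary centre and, after ring opening and proton shift, leaves the β-diketone enolate of 5; under magnesium chelation the central carbon C2 of this enolate adds to the ester carbonyl C1 and methoxide leaves, which forms C1–C2 and delivers the strongly acidic enolised trione as the thermodynamic sink. The closest known reaction types are the γ-acylation of β-keto ester dianions and the biomimetic Claisen cyclisation of 3,5,7-triketo esters to acylphloroglucinols, merged here into a formal [4+2] annulation. Ring B closes by a 6-exo-trig Claisen (Dieckmann-type) condensation. The stereocentre C4 is created without control, because its enolate carbon carries methyl and a primary allylic chain that cannot be told apart through enolate geometry or face, so 6 should be racemic and the configuration is fixed by the resolution of step 3. The step needs acylation at C4 and not at oxygen or at the ester α-carbon (the later C6), and Claisen and not aldol closure (C6 onto the acetyl carbonyl); the first should follow from the higher basicity and nucleophilicity of the γ-carbon of the dianion, the second from the quaternary C4, which denies an aldol product the aromatisation that would make it irreversible, and from the more acidic diketone being the enolate that is present.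

Step 3
Reactants: 6 racemic 2-acetyl-4-geranyl-3,5-dihydroxy-4-methylcyclohexa-2,5-dien-1-one
Product: 7 (4R)-2-acetyl-4-geranyl-3,5-dihydroxy-4-methylcyclohexa-2,5-dien-1-one
Conditions: preparative supercritical-fluid chromatography, amylose tris(3,5-dimethylphenylcarbamate) phase, CO2/MeOH (0.1% HCO2H), 35 °C
Reagents that add atoms: none
Why: Resolution of a racemate by chromatography on a chiral stationary phase: the enantiomers of the acidic enol form diastereomeric complexes of different stability with the amylose carbamate selector and should elute separately, so collecting the (R)-enantiomer (to be assigned by electronic circular dichroism against calculation) fixes the C4 configuration of the target at this point.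

Step 4
Reactants: 8 phloroglucinol; 9 butanoyl chloride
Product: 10 1-(2,4,6-trihydroxyphenyl)butan-1-one
Conditions: AlCl3 (3 equiv), PhNO2, 60 °C; ice, aq. HCl
Reagents that add atoms: none
Why: Friedel–Crafts acylation: the acylium ion from 9 and AlCl3 attacks the very electron-rich ring of 8, and the aryl ketone formed is held as a deactivated aluminium chelate, which should stop the reaction after one acyl group.

Step 5
Reactants: 10 1-(2,4,6-trihydroxyphenyl)butan-1-one; 11 prenyl bromide
Product: 12 1-[2,4,6-trihydroxy-3-(3-methylbut-2-en-1-yl)phenyl]butan-1-one
Conditions: 10% aq. KOH, 0 °C; 11 (0.9 equiv); then aq. HCl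
Reagents that add atoms: none
Why: C-Alkylation of an ambident phloroglucinolate (SN2 on the allylic bromide): in water the hydrogen-bonded oxygens are poor nucleophiles so the ring carbon attacks, the two free ring positions of 10 are equivalent so only one mono-prenyl isomer can form, and the sub-stoichiometric bromide limits double alkylation.

Step 6
Reactants: 7 (4R)-2-acetyl-4-geranyl-3,5-dihydroxy-4-methylcyclohexa-2,5-dien-1-one; 12 1-[2,4,6-trihydroxy-3-(3-methylbut-2-en-1-yl)phenyl]butan-1-one; 13 N,N-dimethylmethyleneiminium iodide (Eschenmoser's salt)
Product: 16 target CNP0227753.1, via Mannich base 14 (not isolated), via ortho-quinone methide 15 (not isolated)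
Conditions: 12, 13 (1.05 equiv), MeCN, 25 °C; then 7, NaOAc (2 equiv), 70 °C
Reagents that add atoms: none
Why: Mannich reaction followed by elimination and Michael addition: 13 aminomethylates the only unsubstituted ring carbon of 12, the Mannich base 14 loses dimethylamine on heating to give ortho-quinone methide 15, and C6 of the vinylogous acid 7, the strongest carbon nucleophile present, adds to its exocyclic carbon with rearomatisation of ring A, while the quaternary C4 stereocentre is not involved.

**Compound list**

1 | methyl 3-oxopentanoate | CCC(=O)CC(=O)OC | starting material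
2 | geranyl bromide, (2E)-1-bromo-3,7-dimethylocta-2,6-diene | BrC/C=C(\C)CCC=C(C)C | starting material
3 | methyl (6E)-4,7,11-trimethyl-3-oxododeca-6,10-dienoate (racemic at C4) | COC(=O)CC(=O)C(C)C/C=C(\C)CCC=C(C)C | intermediate
4 | diketene (4-methylideneoxetan-2-one) | C=C1CC(=O)O1 | starting material
5 | methyl 4-[(2E)-3,7-dimethylocta-2,6-dien-1-yl]-4-methyl-3,5,7-trioxooctanoate (racemic; not isolated) | COC(=O)CC(=O)C(C)(C/C=C(\C)CCC=C(C)C)C(=O)CC(C)=O | intermediate
6 | racemic 2-acetyl-4-[(2E)-3,7-dimethylocta-2,6-dien-1-yl]-3,5-dihydroxy-4-methylcyclohexa-2,5-dien-1-one | CC(=O)C1=C(O)C(C)(C/C=C(\C)CCC=C(C)C)C(O)=CC1=O | intermediate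
7 | (4R)-2-acetyl-4-[(2E)-3,7-dimethylocta-2,6-dien-1-yl]-3,5-dihydroxy-4-methylcyclohexa-2,5-dien-1-one | C1=C(O)[C@@](C)(C/C=C(\C)CCC=C(C)C)C(O)=C(C(C)=O)C1=O | intermediate
8 | phloroglucinol (benzene-1,3,5-triol) | Oc1cc(O)cc(O)c1 | starting material
9 | butanoyl chloride | CCCC(=O)Cl | starting material
10 | 1-(2,4,6-trihydroxyphenyl)butan-1-one | CCCC(=O)c1c(O)cc(O)cc1O | intermediate
11 | prenyl bromide (1-bromo-3-methylbut-2-ene) | CC(C)=CCBr | starting material
12 | 1-[2,4,6-trihydroxy-3-(3-methylbut-2-en-1-yl)phenyl]butan-1-one | CCCC(=O)c1c(O)c(CC=C(C)C)c(O)cc1O | intermediate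
13 | N,N-dimethylmethyleneiminium iodide (Eschenmoser's salt) | C=[N+](C)C.[I-] | starting material
14 | 1-[3-[(dimethylamino)methyl]-2,4,6-trihydroxy-5-(3-methylbut-2-en-1-yl)phenyl]butan-1-one (Mannich base; not isolated) | CCCC(=O)c1c(O)c(CC=C(C)C)c(O)c(CN(C)C)c1O | intermediate
15 | 2-butanoyl-3,5-dihydroxy-6-methylidene-4-(3-methylbut-2-en-1-yl)cyclohexa-2,4-dien-1-one (ortho-quinone methide; not isolated) | C=C1C(=O)C(C(=O)CCC)=C(O)C(CC=C(C)C)=C1O | intermediate
16 | target CNP0227753.1: (R)-7 joined at C6 through CH2 to the free ring carbon of 12 | CCCC(=O)c1c(O)c(CC=C(C)C)c(O)c(CC2=C(O)[C@@](C)(C/C=C(\C)CCC=C(C)C)C(O)=C(C(C)=O)C2=O)c1O | target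

**Step count and risks**

Total: 6 steps. Longest linear sequence: 4 steps (steps 1, 2, 3 and 6); ring A is made in 2 steps (4 and 5) before the union.

Steps most likely to fail:

Step 2 (key step). Proton transfer from diketene to the hindered tertiary carbanion may outrun acylation. During the closing stage, aldol-type closure or retro-Claisen cleavage at the quaternary carbon may compete with the Claisen condensation. The fallback sets out from 3 and returns at 6, and builds the ring stepwise with the acetyl group attached last. γ-Acetylation of the dianion of 3 with N-methoxy-N-methylacetamide (a weakly acidic acyl donor whose tetrahedral adduct is stable until work-up) should give methyl 4-geranyl-4-methyl-3,5-dioxohexanoate F1. Dieckmann-type Claisen closure of its methyl ketone enolate onto the ester (KOt-Bu, THF) should give the achiral 2-geranyl-2-methylcyclohexane-1,3,5-trione F2. O-Acetylation (Ac2O, Et3N) and 4-(dimethylamino)pyridine-catalysed O-to-C acyl migration should then give racemic 6.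

Step 6. The aminomethyl or methylene unit may be exchanged between the partners, which leads to symmetrical dimers. The prenyl or geranyl chain may also cyclise onto a neighbouring enol or phenol oxygen under heat and trace acid. The fallback sets out from 12 and returns at 16, and brings in the bridge carbon at the aldehyde level. Vilsmeier–Haack formylation of 12 (POCl3, DMF; aq. NaOAc) should give 3-butanoyl-2,4,6-trihydroxy-5-(3-methylbut-2-en-1-yl)benzaldehyde F3. A three-component reductive alkylation of 7 with this aldehyde should then give 16: Knoevenagel condensation at C6 and in situ transfer hydrogenation of the alkylidene by Hantzsch ester (L-proline cat., CH2Cl2, 25 °C).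

Step 5. Over-alkylation to the 3,5-diprenyl and geminal diprenyl (dearomatised) products, and O-alkylation, may consume the phenolate. The fallback sets out from 10 and returns at 12. It replaces the phenolate SN2 reaction by an acid-mediated Friedel–Crafts prenylation through the prenyl cation (2-methylbut-3-en-2-ol as limiting reagent, BF3·OEt2, dioxane, 25 °C), which is C-selective. It makes no compound outside the list (F0).

**Further compounds**

F1 | step 2 | methyl 4-[(2E)-3,7-dimethylocta-2,6-dien-1-yl]-4-methyl-3,5-dioxohexanoate (racemic) | COC(=O)CC(=O)C(C)(C/C=C(\C)CCC=C(C)C)C(C)=O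
F2 | step 2 | 2-[(2E)-3,7-dimethylocta-2,6-dien-1-yl]-2-methylcyclohexane-1,3,5-trione (achiral, written as the dienol) | O=C1C=C(O)C(C)(C/C=C(\C)CCC=C(C)C)C(O)=C1
F3 | step 6 | 3-butanoyl-2,4,6-trihydroxy-5-(3-methylbut-2-en-1-yl)benzaldehyde | CCCC(=O)c1c(O)c(CC=C(C)C)c(O)c(C=O)c1O
F0 | step 5 | none | none
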